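Halimane numbering is used. The bond shared by the cyclopentane and the cycloheptanone, C1–C5, links the tertiary carbinol C5 (flanked by C4Me2) to C1, the CH alpha to the C10 ketone: a beta-hydroxy ketone, hence an aldol retron. Cutting it leads back to a ten-membered 5,10-dione (C3 hydroxyl free, butenolide side chain already on the quaternary C9). In step 9 the C10 enolate adds across that ring to the C5 carbonyl, closing both rings and creating C1 and C5 in one operation. The dione comes from ozonolysis of a Δ5(10)-octalin built by conjugate methylation/enolate vinylation, enol triflate coupling, butenolide Suzuki coupling, Shi epoxidation and epoxy-olefin cyclisation.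

Key step: step 9

Remark: atom labels are C1–C10 ring carbons (C4 = CMe2, C8 = CHMe, C9 = quaternary carbon, C5/C10 = olefin carbons of the octalin and later the two ketones), C11–C12 the ethylene link, C13–C16 the butenolide.
Remark: compound 1 is the six-membered enone, SMILES CC1=CCCCC1=O.
Assumption: in step 1 the phosphoramidite antipode that leads to the 3R ketone is used (to be fixed by a correlation experiment); racemic 2 suffices because sulfur is lost in step 2.

Step 1
Reactants: 1 2-methylcyclohex-2-en-1-one; 2 phenyl vinyl sulfoxide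
Product: 4 (2S,3R)-2,3-dimethyl-2-[2-(phenylsulfinyl)ethyl]cyclohexan-1-one, via aluminium enolate 3 (not isolated)
Conditions: Me3Al, CuTC (cat.), binaphthol-derived chiral phosphoramidite (cat.), Et2O, −30 °C; then MeLi, THF, −78 °C; then 2, −78 → 0 °C; aq. NH4Cl
Reagents that add atoms: trimethylaluminium C[Al](C)C
Why: Cu-catalysed asymmetric conjugate addition sets C8 (3R) under ligand control, and after MeLi activation the regiodefined enolate undergoes Michael addition to the vinyl sulfoxide (a vinyl cation equivalent) on the face anti to the new C8 methyl, so the quaternary C9 forms with the two methyl groups cis.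

Step 2
Reactants: 4 (2S,3R)-2,3-dimethyl-2-[2-(phenylsulfinyl)ethyl]cyclohexan-1-one
Product: 5 (2S,3R)-2,3-dimethyl-2-vinylcyclohexan-1-one
Conditions: toluene, solid NaHCO3 (cat.), 110 °C
Reagents that add atoms: none
Why: Thermal syn-elimination of the sulfoxide can take a hydrogen only from the CH2 attached to the quaternary carbon, so the vinyl group forms regiospecifically and no stereocentre is touched.

Step 3
Reactants: 5 (2S,3R)-2,3-dimethyl-2-vinylcyclohexan-1-one
Product: 7 (5R,6S)-5,6-dimethyl-6-vinylcyclohex-1-en-1-yl trifluoromethanesulfonate, via potassium enolate 6 (not isolated)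
Conditions: KHMDS, THF, −78 °C; PhNTf2, −78 → 0 °C
Reagents that add atoms: N-phenylbis(trifluoromethanesulfonimide) O=S(=O)(N(c1ccccc1)S(=O)(=O)C(F)(F)F)C(F)(F)F
Why: The ketone can enolise only towards C5 because C9 is quaternary, so deprotonation and O-triflation give a single enol triflate that fixes the later ring double bond between C5 and C10.

Step 4
Reactants: 7 (5R,6S)-5,6-dimethyl-6-vinylcyclohex-1-en-1-yl trifluoromethanesulfonate; 8 5-bromo-2-methylpent-2-ene
Product: 10 (5R,6S)-5,6-dimethyl-1-(4-methylpent-3-en-1-yl)-6-vinylcyclohex-1-ene, via homoprenylmagnesium bromide 9 (not isolated)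
Conditions: 8, Mg, THF, rt; then 7, Fe(acac)3 (cat.), THF/NMP, −30 → 0 °C
Reagents that add atoms: none
Why: Iron-catalysed Kumada cross-coupling of an alkenyl triflate with a primary alkyl Grignard reagent is fast at low temperature, keeps the ring olefin where the triflate placed it and leaves the isolated olefins untouched.

Step 5
Reactants: 10 (5R,6S)-5,6-dimethyl-1-(4-methylpent-3-en-1-yl)-6-vinylcyclohex-1-ene; 11 4-bromofuran-2(5H)-one
Product: 13 4-{2-[(1S,6R)-1,6-dimethyl-2-(4-methylpent-3-en-1-yl)cyclohex-2-en-1-yl]ethyl}furan-2(5H)-one, via alkyl-9-BBN adduct 12 (not isolated)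
Conditions: 9-BBN, THF, 0 °C → rt; then 11, PdCl2(dppf) (cat.), AsPh3 (cat.), aq. K3PO4, DMF, rt → 40 °C
Reagents that add atoms: none
Why: 9-BBN hydroborates only the monosubstituted vinyl group (boron on C12) in the presence of two trisubstituted olefins, and B-alkyl Suzuki–Miyaura coupling with the β-bromobutenolide then forms C12–C13 under mildly basic conditions that the lactone should tolerate.

Step 6
Reactants: 13 4-{2-[(1S,6R)-1,6-dimethyl-2-(4-methylpent-3-en-1-yl)cyclohex-2-en-1-yl]ethyl}furan-2(5H)-one
Product: 14 4-{2-[(1S,6R)-2-{2-[(2R)-3,3-dimethyloxiran-2-yl]ethyl}-1,6-dimethylcyclohex-2-en-1-yl]ethyl}furan-2(5H)-one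
Conditions: D-fructose-derived Shi ketone (cat.), Oxone, K2CO3, Bu4NHSO4 (cat.), MeCN/DMM/aq. buffer (pH 10.5), 0 °C
Reagents that add atoms: potassium peroxymonosulfate (Oxone) [K+].[O-]S(=O)(=O)OO
Why: Shi asymmetric epoxidation transfers oxygen through a spiro transition state to the face of the Me2C=CH olefin that is expected to give the (R)-epoxide (C3), while the ring olefin is shielded by the adjacent quaternary C9 and the butenolide olefin is electron-poor.

Step 7
Reactants: 14 4-{2-[(1S,6R)-2-{2-[(2R)-3,3-dimethyloxiran-2-yl]ethyl}-1,6-dimethylcyclohex-2-en-1-yl]ethyl}furan-2(5H)-one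
Product: 16 4-{2-[(1S,2R,6R)-6-hydroxy-1,2,5,5-tetramethyl-1,2,3,4,5,6,7,8-octahydronaphthalen-1-yl]ethyl}furan-2(5H)-one, via aluminium alkoxide 15 (not isolated)
Conditions: MeAlCl2 (2.2 equiv), CH2Cl2, −78 °C; aq. Rochelle salt
Reagents that add atoms: none
Why: Lewis-acid activation opens the epoxide at the tertiary C4, the ring olefin attacks through C5 in a 6-endo cation–olefin cyclisation to the tertiary C10 cation, and loss of the C5 proton (taken up by the Al–Me group) should give the tetrasubstituted ring-fusion olefin, with C3 keeping the epoxide configuration because its C–O bond is not broken.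

Step 8
Reactants: 16 4-{2-[(1S,2R,6R)-6-hydroxy-1,2,5,5-tetramethyl-1,2,3,4,5,6,7,8-octahydronaphthalen-1-yl]ethyl}furan-2(5H)-one
Product: 18 4-{2-[(1S,5R,10R)-5-hydroxy-1,6,6,10-tetramethyl-2,7-dioxocyclodecyl]ethyl}furan-2(5H)-one, via ozonide 17 (not isolated)
Conditions: O3, CH2Cl2, −78 °C (Sudan Red end-point); then Me2S, −78 °C → rt; used after a short filtration
Reagents that add atoms: ozone [O-][O+]=O
Why: Ozonolysis cleaves the electron-rich tetrasubstituted C5=C10 olefin far faster than the conjugated butenolide olefin, and reductive work-up of the ozonide releases the two ring ketones without touching a stereocentre.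

Step 9
Reactants: 18 4-{2-[(1S,5R,10R)-5-hydroxy-1,6,6,10-tetramethyl-2,7-dioxocyclodecyl]ethyl}furan-2(5H)-one
Product: 21 4-{2-[(2R,3aS,5S,6R,8aS)-2,8a-dihydroxy-1,1,5,6-tetramethyl-4-oxodecahydroazulen-5-yl]ethyl}furan-2(5H)-one, via boron enolate 19 (not isolated), via boron aldolate 20 (not isolated)
Conditions: n-Bu2BOTf (2.2 equiv), i-Pr2NEt (2.6 equiv), CH2Cl2, −78 → 0 °C; pH 7 buffer/MeOH, 0 °C
Reagents that add atoms: none
Why: The first equivalent of Bu2BOTf borylates O3, and this borinate chelates the C5 carbonyl in a six-membered ring (the activation used in Narasaka–Prasad reductions), which makes C5=O a good acceptor but, with no leaving group left on boron, not a site of soft enolisation; the second equivalent with i-Pr2NEt enolises the only free ketone, C10, towards C1 (C9 is quaternary), and the enol borinate adds across the ten-membered ring to C5. The closest known reaction type is the transannular aldol of cyclodecane-1,6-diones to hydroxy-hydroazulenones, run here as a boron-mediated aldol addition. The cyclopentane closes in 5-(enolexo)-exo-trig mode and the cycloheptanone in 7-(enolendo)-exo-trig mode, both through the single C1–C5 bond. C5 is controlled by the O3–B–O5 chelate, which can only end as a cis-fused dioxaborinane on the new five-membered ring and so places the new hydroxyl cis to O3; C1 is controlled by the aldolate in which O5 and the C10 carbonyl share a boron (C10 cis to O5, hence trans ring fusion), and because C1 stays alpha to the ketone it can still settle into this arrangement, which is hydrogen-bonded after work-up. The step needs C5 as acceptor and C10 as donor (the reverse pairing, C6 onto C10, would give an isomeric hydroazulene), which the chelate secures, and it needs the butenolide and the C3–C4 bond to stay intact, which the absence of free alkoxide and the low temperature should ensure.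

Compound list
1 | 2-methylcyclohex-2-en-1-one | CC1=CCCCC1=O | starting material
2 | phenyl vinyl sulfoxide (racemic) | C=CS(=O)c1ccccc1 | starting material
3 | dimethylaluminium (3R)-2,3-dimethylcyclohex-1-en-1-olate | C[C@@H]1CCCC(O[Al](C)C)=C1C | intermediate
4 | (2S,3R)-2,3-dimethyl-2-[2-(phenylsulfinyl)ethyl]cyclohexan-1-one (both sulfur epimers) | C[C@@H]1CCCC(=O)[C@@]1(C)CCS(=O)c1ccccc1 | intermediate
5 | (2S,3R)-2,3-dimethyl-2-vinylcyclohexan-1-one | C[C@@H]1CCCC(=O)[C@@]1(C)C=C | intermediate
6 | potassium (5R,6S)-5,6-dimethyl-6-vinylcyclohex-1-en-1-olate | C[C@@H]1CCC=C([O-])[C@@]1(C)C=C.[K+] | intermediate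
7 | (5R,6S)-5,6-dimethyl-6-vinylcyclohex-1-en-1-yl trifluoromethanesulfonate | C[C@@H]1CCC=C(OS(=O)(=O)C(F)(F)F)[C@@]1(C)C=C | intermediate
8 | 5-bromo-2-methylpent-2-ene | CC(C)=CCCBr | starting material
9 | (4-methylpent-3-en-1-yl)magnesium bromide | CC(C)=CCC[Mg]Br | intermediate
10 | (5R,6S)-5,6-dimethyl-1-(4-methylpent-3-en-1-yl)-6-vinylcyclohex-1-ene | C[C@@H]1CCC=C(CCC=C(C)C)[C@@]1(C)C=C | intermediate
11 | 4-bromofuran-2(5H)-one | BrC1=CC(=O)OC1 | starting material
12 | 9-{2-[(1S,6R)-1,6-dimethyl-2-(4-methylpent-3-en-1-yl)cyclohex-2-en-1-yl]ethyl}-9-borabicyclo[3.3.1]nonane | C[C@@H]1CCC=C(CCC=C(C)C)[C@@]1(C)CCB1C2CCCC1CCC2 | intermediate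
13 | 4-{2-[(1S,6R)-1,6-dimethyl-2-(4-methylpent-3-en-1-yl)cyclohex-2-en-1-yl]ethyl}furan-2(5H)-one | C[C@@H]1CCC=C(CCC=C(C)C)[C@@]1(C)CCC1=CC(=O)OC1 | intermediate
14 | 4-{2-[(1S,6R)-2-{2-[(2R)-3,3-dimethyloxiran-2-yl]ethyl}-1,6-dimethylcyclohex-2-en-1-yl]ethyl}furan-2(5H)-one | C[C@@H]1CCC=C(CC[C@H]2OC2(C)C)[C@@]1(C)CCC1=CC(=O)OC1 | intermediate
15 | dichloroaluminium alkoxide of 16 | C[C@@H]1CCC2=C(CC[C@@H](O[Al](Cl)Cl)C2(C)C)[C@@]1(C)CCC1=CC(=O)OC1 | intermediate
16 | 4-{2-[(1S,2R,6R)-6-hydroxy-1,2,5,5-tetramethyl-1,2,3,4,5,6,7,8-octahydronaphthalen-1-yl]ethyl}furan-2(5H)-one | C[C@@H]1CCC2=C(CC[C@@H](O)C2(C)C)[C@@]1(C)CCC1=CC(=O)OC1 | intermediate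
17 | ozonide (1,2,4-trioxolane across C5 and C10) of 16 | C[C@@H]1CCC23OOC(O2)(CC[C@@H](O)C3(C)C)[C@@]1(C)CCC1=CC(=O)OC1 | intermediate
18 | 4-{2-[(1S,5R,10R)-5-hydroxy-1,6,6,10-tetramethyl-2,7-dioxocyclodecyl]ethyl}furan-2(5H)-one | C[C@@H]1CCC(=O)C(C)(C)[C@H](O)CCC(=O)[C@@]1(C)CCC1=CC(=O)OC1 | intermediate
19 | O3-dibutylborinate, C10(O)=C1 enol dibutylborinate of 18 | C[C@@H]1CCC(=O)C(C)(C)[C@H](OB(CCCC)CCCC)CC=C(OB(CCCC)CCCC)[C@@]1(C)CCC1=CC(=O)OC1 | intermediate
20 | O3,O5-bis(dibutylborinate) of 21 | C[C@@H]1CC[C@]2(OB(CCCC)CCCC)[C@H](C[C@@H](OB(CCCC)CCCC)C2(C)C)C(=O)[C@@]1(C)CCC1=CC(=O)OC1 | intermediate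
21 | 4-{2-[(2R,3aS,5S,6R,8aS)-2,8a-dihydroxy-1,1,5,6-tetramethyl-4-oxodecahydroazulen-5-yl]ethyl}furan-2(5H)-one (CNP0077405.1) | C[C@@H]1CC[C@]2(O)[C@H](C[C@@H](O)C2(C)C)C(=O)[C@@]1(C)CCC1=CC(=O)OC1 | target

Total step count: 9. Longest linear sequence: 9 steps (1 → 21).

Steps most likely to fail

Step 9. Enolisation may also occur on the C5 ketone (towards C6) if the O3-borinate chelate is loose, leading into the reverse transannular aldol, or the enol borinate may add too slowly to a ketone acceptor.

Step 7. After ring closure the C10 cation may lose the C1 proton instead of the C5 proton (trisubstituted instead of ring-fusion olefin), be captured by O3, or undergo 1,2-shifts. Fallback: setting out from 14, ring closure and olefin placement are separated. The C1-deprotonation product, the Δ1(10) olefin 4-{2-[(1S,2R,6R)-6-hydroxy-1,2,5,5-tetramethyl-1,2,3,4,4a,5,6,7-octahydronaphthalen-1-yl]ethyl}furan-2(5H)-one F1, is taken on and isomerised under thermodynamic control (p-TsOH, benzene, 60 °C, or HI in benzene) to the tetrasubstituted olefin, rejoining the route at 16.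

Step 1. The hindered tetrasubstituted enolate may add sluggishly to the vinyl sulfoxide, be quenched by proton transfer, or add twice after enolate equilibration. Fallback: setting out from 1, the same conjugate methylation is followed by trapping with allyl bromide (MeLi, THF/DMPU) to give (2S,3R)-2-allyl-2,3-dimethylcyclohexan-1-one F2. Ruthenium hydride isomerisation (RuHCl(CO)(PPh3)3, toluene, 80 °C) gives the propenyl ketone (2R,3R)-2,3-dimethyl-2-[(1E)-prop-1-en-1-yl]cyclohexan-1-one F3. Ozonolysis (O3, CH2Cl2, −78 °C; Me2S) gives the keto aldehyde (1R,2R)-1,2-dimethyl-6-oxocyclohexane-1-carbaldehyde F4. Wittig methylenation (Ph3P=CH2, THF, −78 → 0 °C), selective for the aldehyde over the hindered ketone, returns to the route at 5.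

Further compounds
F1 | step 7 | 4-{2-[(1S,2R,6R)-6-hydroxy-1,2,5,5-tetramethyl-1,2,3,4,4a,5,6,7-octahydronaphthalen-1-yl]ethyl}furan-2(5H)-one (C4a epimers) | C[C@@H]1CCC2C(=CC[C@@H](O)C2(C)C)[C@@]1(C)CCC1=CC(=O)OC1
F2 | step 1 | (2S,3R)-2-allyl-2,3-dimethylcyclohexan-1-one | C[C@@H]1CCCC(=O)[C@@]1(C)CC=C
F3 | step 1 | (2R,3R)-2,3-dimethyl-2-[(1E)-prop-1-en-1-yl]cyclohexan-1-one | C[C@@H]1CCCC(=O)[C@@]1(C)/C=C/C
F4 | step 1 | (1R,2R)-1,2-dimethyl-6-oxocyclohexane-1-carbaldehyde | C[C@@H]1CCCC(=O)[C@@]1(C)C=O
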